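**Plan**
- Retrosynthesis: after removal of four benzyl ethers and the C5 methyl ether, the 5,7-dihydroxyflavonol unit is opened at O1–C2 and C3–OH (Algar–Flynn–Oyamada) and at C2–C3 (Claisen–Schmidt) to an aryl aldehyde and a phloroacetophenone.
- The 7-methoxyflavonol unit is cut at O1–C8a and C4–C4a. Its ring C joins ring A at two adjacent carbons, C8a bearing the ring oxygen and C4a bearing the carbonyl next to the C5 oxygen; this is the addition pattern of an enol oxygen with a cis ester across 3,5-dimethoxybenzyne.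
- The ketoester is cut at the future C2–C3 bond (aldol, then oxidation) and the diaryl ether at C4'–O (SNAr of a 4-fluorobenzaldehyde by vanillin acetal).
- Forward: aryne precursor (steps 1–3) and ketoester (steps 4–8) are made separately; ring C of the methoxylated unit closes in step 9; chalcone (step 12), ring C of the second unit (step 13) and global deprotection (step 14) follow.
- Stereochemistry: the target has no stereocentre; the racemic centres of 16, 17, 25 and 27 are all erased on the way, and the E-alkene of chalcone 26 is set thermodynamically and then consumed.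

Key step: step 9

Remark on the chemistry: 3,5-dimethoxyphenol delivers the silyl triflate with silicon between the triflate and a methoxy group, 3,5-dimethoxy-2-(trimethylsilyl)phenyl triflate. Its positional isomer with silicon and triflate exchanged would release the same 3,5-dimethoxybenzyne but would have to come from 2,4-dimethoxyphenol, so the former is used.

Step 1
Reactants: 1 3,5-dimethoxyphenol
Product: 2 3,5-dimethoxyphenyl isopropylcarbamate
Conditions: i-PrNCO, Et3N (cat.), CH2Cl2, rt
Reagents that add atoms: isopropyl isocyanate, CC(C)N=C=O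
Why: Base-catalysed addition of the phenol to the isocyanate (carbamoylation) should install the N-isopropyl carbamate that directs the next metalation and is later removed under mild base.

Step 2
Reactants: 2 3,5-dimethoxyphenyl isopropylcarbamate
Product: 6 3,5-dimethoxy-2-(trimethylsilyl)phenyl isopropylcarbamate, via N-silyl carbamate 3 (not isolated), via ortho-lithiated carbamate 4 (not isolated), via N-silyl C-silyl carbamate 5 (not isolated)
Conditions: t-BuMe2SiOTf (TBSOTf), TMEDA, Et2O, 0 °C to rt; n-BuLi, TMEDA, −78 °C; TMSCl, −78 °C to rt; aq. NaHSO4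
Reagents that add atoms: chlorotrimethylsilane, C[Si](C)(C)Cl
Why: Directed ortho-metalation of the transiently N-silylated carbamate should occur at C2, the position flanked by the carbamate and a methoxy group (cooperative direction), and the aryllithium is silylated at −78 °C before an anionic Fries shift can compete, the N–Si bond being hydrolysed on work-up.

Step 3
Reactants: 6 3,5-dimethoxy-2-(trimethylsilyl)phenyl isopropylcarbamate
Product: 8 3,5-dimethoxy-2-(trimethylsilyl)phenyl trifluoromethanesulfonate, via ortho-silylphenol 7 (not isolated)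
Conditions: DBU, Et2NH, MeCN, 40 °C; then PhNTf2, rt
Reagents that add atoms: N-phenylbis(trifluoromethanesulfonimide), O=S(=O)(N(c1ccccc1)S(=O)(=O)C(F)(F)F)C(F)(F)F
Why: Base-induced elimination of the carbamate to the phenoxide and isopropyl isocyanate (trapped by Et2NH as a urea), followed by triflation of the phenoxide in the same flask, is the established carbamate-to-triflate conversion for ortho-silylaryl aryne precursors.

Step 4
Reactants: 9 vanillin
Product: 10 4-(1,3-dioxolan-2-yl)-2-methoxyphenol
Conditions: HOCH2CH2OH, pTsOH·H2O (cat.), toluene, reflux with azeotropic removal of water; Et3N quench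
Reagents that add atoms: ethylene glycol, OCCO
Why: Acid-catalysed acetalisation masks the aldehyde as a base-stable 1,3-dioxolane and leaves the phenol free for the ether formation.

Step 5
Reactants: 11 4-fluoro-3-hydroxybenzaldehyde
Product: 12 3-(benzyloxy)-4-fluorobenzaldehyde
Conditions: BnBr, K2CO3, DMF, rt
Reagents that add atoms: benzyl bromide, BrCc1ccccc1
Why: Williamson etherification of the phenol proceeds at room temperature, where the fluorine para to the formyl group is not yet displaced.

Step 6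
Reactants: 10 4-(1,3-dioxolan-2-yl)-2-methoxyphenol; 12 3-(benzyloxy)-4-fluorobenzaldehyde
Product: 13 3-(benzyloxy)-4-[4-(1,3-dioxolan-2-yl)-2-methoxyphenoxy]benzaldehyde
Conditions: K2CO3, DMF, 110 °C
Reagents that add atoms: none
Why: Nucleophilic aromatic substitution (SNAr) of the fluorine para to the formyl group by the electron-rich phenoxide of 10 is a well-precedented diaryl ether synthesis, and the acetal ensures that only one free aldehyde is present afterwards.

Step 7
Reactants: 13 3-(benzyloxy)-4-[4-(1,3-dioxolan-2-yl)-2-methoxyphenoxy]benzaldehyde; 14 methyl 2-(benzyloxy)acetate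
Product: 16 methyl 2-(benzyloxy)-3-{3-(benzyloxy)-4-[4-(1,3-dioxolan-2-yl)-2-methoxyphenoxy]phenyl}-3-hydroxypropanoate (mixture of racemic diastereomers), via lithium enolate 15 (not isolated)
Conditions: 14, LiN(i-Pr)2, THF, −78 °C; then 13, −78 °C; AcOH quench
Reagents that add atoms: none
Why: Aldol addition of the preformed lithium glycolate enolate to the aryl aldehyde should be clean at −78 °C; the two new stereocentres form without control, which does not matter because one is removed in step 8 and the other in step 9.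

Step 8
Reactants: 16 methyl 2-(benzyloxy)-3-{3-(benzyloxy)-4-[4-(1,3-dioxolan-2-yl)-2-methoxyphenoxy]phenyl}-3-hydroxypropanoate
Product: 17 methyl 2-(benzyloxy)-3-{3-(benzyloxy)-4-[4-(1,3-dioxolan-2-yl)-2-methoxyphenoxy]phenyl}-3-oxopropanoate (racemic)
Conditions: IBX, EtOAc, 75 °C
Reagents that add atoms: none
Why: IBX oxidation of the benzylic secondary alcohol gives the ketoester under essentially neutral conditions that the dioxolane and the benzyl ethers tolerate, and no stereocentre is created.

Step 9
Reactants: 8 3,5-dimethoxy-2-(trimethylsilyl)phenyl trifluoromethanesulfonate; 17 methyl 2-(benzyloxy)-3-{3-(benzyloxy)-4-[4-(1,3-dioxolan-2-yl)-2-methoxyphenoxy]phenyl}-3-oxopropanoate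
Product: 21 3-(benzyloxy)-2-{3-(benzyloxy)-4-[4-(1,3-dioxolan-2-yl)-2-methoxyphenoxy]phenyl}-5,7-dimethoxy-4H-chromen-4-one, via caesium enolate 18 (not isolated), via 3,5-dimethoxybenzyne 19 (not isolated), via aryl caesium enol ether 20 (not isolated)
Conditions: CsF (4 equiv), THF, 65 °C, slow addition of 8 (1.5 equiv)
Reagents that add atoms: none
Why: Proposed new method: CsF strips the silyl group from 8 with loss of triflate to release aryne 19 and, as a base, converts 17 into its chelated caesium enolate 18; the ketone-derived enolate oxygen adds to the aryne carbon remote from the flanking methoxy group (the future C8a), which places the aryl anion of 20 on the carbon next to that methoxy group (the future C4a), and this anion attacks the cis-disposed methyl ester with loss of methoxide. The closest known reaction type is the CsF-promoted annulation of arynes with salicylate esters to xanthones (O-arylation followed by intramolecular acylation), of which a ketoester enol is the open-chain counterpart; new here is the use of an enolate that could also react at carbon. Ring C closes by a 6-exo-trig acyl substitution that forms O1–C8a and C4–C4a. No stereocentre is formed, and the racemic centre of 17 becomes sp2. The step needs O- over C-arylation, expected because the enolate carbon is fully substituted and carries the benzyloxy group, so that carbon attack would build a congested quaternary centre, and because the loosely paired caesium enolate carries its charge on oxygen; it also needs the 5,7- and not the 6,8-dimethoxy orientation, which the methoxy group beside the triple bond secures by polarising the aryne and stabilising the adjacent aryl anion. Ring closure must outrun protonation of the aryl anion, for which THF (no acidic C–H bonds, unlike MeCN) and slow addition of 8 are chosen.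

Step 10
Reactants: 21 3-(benzyloxy)-2-{3-(benzyloxy)-4-[4-(1,3-dioxolan-2-yl)-2-methoxyphenoxy]phenyl}-5,7-dimethoxy-4H-chromen-4-one
Product: 22 4-{2-(benzyloxy)-4-[3-(benzyloxy)-5,7-dimethoxy-4-oxo-4H-chromen-2-yl]phenoxy}-3-methoxybenzaldehyde
Conditions: 1 M HCl, THF, rt
Reagents that add atoms: water, O
Why: Acid-catalysed acetal hydrolysis frees the aldehyde, while the aryl ethers and the 3-alkoxychromone are stable to dilute acid at room temperature.

Step 11
Reactants: 23 2',4',6'-trihydroxyacetophenone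
Product: 24 1-[2,4-bis(benzyloxy)-6-hydroxyphenyl]ethan-1-one
Conditions: BnBr (2.1 equiv), K2CO3, DMF, rt
Reagents that add atoms: benzyl bromide, BrCc1ccccc1
Why: Williamson benzylation takes the two more nucleophilic phenols, whereas the third is hydrogen-bonded to the ketone carbonyl and stays free, as needed for the later ring closure.

Step 12
Reactants: 22 4-{2-(benzyloxy)-4-[3-(benzyloxy)-5,7-dimethoxy-4-oxo-4H-chromen-2-yl]phenoxy}-3-methoxybenzaldehyde; 24 1-[2,4-bis(benzyloxy)-6-hydroxyphenyl]ethan-1-one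
Product: 26 (E)-1-[2,4-bis(benzyloxy)-6-hydroxyphenyl]-3-(4-{2-(benzyloxy)-4-[3-(benzyloxy)-5,7-dimethoxy-4-oxo-4H-chromen-2-yl]phenoxy}-3-methoxyphenyl)prop-2-en-1-one, via aldol adduct 25 (not isolated)
Conditions: KOH (50% aq.), EtOH/THF, rt
Reagents that add atoms: none
Why: Claisen–Schmidt condensation of the acetophenone enolate with the non-enolisable aldehyde gives, after dehydration of aldol 25 under thermodynamic control, the E-chalcone, the flavone of 22 having no acidic position.

Step 13
Reactants: 26 (E)-1-[2,4-bis(benzyloxy)-6-hydroxyphenyl]-3-(4-{2-(benzyloxy)-4-[3-(benzyloxy)-5,7-dimethoxy-4-oxo-4H-chromen-2-yl]phenoxy}-3-methoxyphenyl)prop-2-en-1-one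
Product: 28 5,7-bis(benzyloxy)-2-(4-{2-(benzyloxy)-4-[3-(benzyloxy)-5,7-dimethoxy-4-oxo-4H-chromen-2-yl]phenoxy}-3-methoxyphenyl)-3-hydroxy-4H-chromen-4-one, via trans-dihydroflavonol 27 (not isolated)
Conditions: H2O2 (30% aq.), NaOH (aq.), MeOH/THF, 0 °C to rt
Reagents that add atoms: hydrogen peroxide, OO
Why: In the Algar–Flynn–Oyamada reaction alkaline hydrogen peroxide converts the 2'-hydroxychalcone through the racemic trans-dihydroflavonol 27 into the flavonol, the transient stereocentres being removed by oxidation in the same flask and low temperature favouring closure to the six-membered ring over the aurone pathway.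

Step 14
Reactants: 28 5,7-bis(benzyloxy)-2-(4-{2-(benzyloxy)-4-[3-(benzyloxy)-5,7-dimethoxy-4-oxo-4H-chromen-2-yl]phenoxy}-3-methoxyphenyl)-3-hydroxy-4H-chromen-4-one
Product: 29 2-{4-[4-(3,5-dihydroxy-7-methoxy-4-oxo-4H-chromen-2-yl)-2-hydroxyphenoxy]-3-methoxyphenyl}-3,5,7-trihydroxy-4H-chromen-4-one (target)
Conditions: BCl3 (excess), C6HMe5, CH2Cl2, −78 °C to 0 °C; MeOH then aq. HCl
Reagents that add atoms: none
Why: Lewis-acid ether cleavage with BCl3 should remove the four aryl benzyl ethers at low temperature (pentamethylbenzene trapping the benzyl cations) and, on warming, only the C5 methyl ether that is chelated to the C4 carbonyl, leaving the unchelated 7-methoxy and guaiacyl methoxy groups intact.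

**Compound list**
1 | 3,5-dimethoxyphenol | COc1cc(O)cc(OC)c1 | starting material
2 | 3,5-dimethoxyphenyl isopropylcarbamate | CC(C)NC(=O)Oc1cc(OC)cc(OC)c1 | intermediate
3 | 3,5-dimethoxyphenyl N-(tert-butyldimethylsilyl)-N-isopropylcarbamate (not isolated) | CC(C)N(C(=O)Oc1cc(OC)cc(OC)c1)[Si](C)(C)C(C)(C)C | intermediate
4 | 2-lithio derivative of 3 (not isolated) | [Li]c1c(OC)cc(OC)cc1OC(=O)N(C(C)C)[Si](C)(C)C(C)(C)C | intermediate
5 | 3,5-dimethoxy-2-(trimethylsilyl)phenyl N-(tert-butyldimethylsilyl)-N-isopropylcarbamate (not isolated) | COc1cc(OC)c([Si](C)(C)C)c(OC(=O)N(C(C)C)[Si](C)(C)C(C)(C)C)c1 | intermediate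
6 | 3,5-dimethoxy-2-(trimethylsilyl)phenyl isopropylcarbamate | COc1cc(OC)c([Si](C)(C)C)c(OC(=O)NC(C)C)c1 | intermediate
7 | 3,5-dimethoxy-2-(trimethylsilyl)phenol (not isolated) | COc1cc(OC)c([Si](C)(C)C)c(O)c1 | intermediate
8 | 3,5-dimethoxy-2-(trimethylsilyl)phenyl trifluoromethanesulfonate | COc1cc(OC)c([Si](C)(C)C)c(OS(=O)(=O)C(F)(F)F)c1 | intermediate
9 | vanillin | COc1cc(C=O)ccc1O | starting material
10 | 4-(1,3-dioxolan-2-yl)-2-methoxyphenol | COc1cc(C2OCCO2)ccc1O | intermediate
11 | 4-fluoro-3-hydroxybenzaldehyde | O=Cc1ccc(F)c(O)c1 | starting material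
12 | 3-(benzyloxy)-4-fluorobenzaldehyde | O=Cc1ccc(F)c(OCc2ccccc2)c1 | intermediate
13 | 3-(benzyloxy)-4-[4-(1,3-dioxolan-2-yl)-2-methoxyphenoxy]benzaldehyde | O=Cc1ccc(Oc2ccc(C3OCCO3)cc2OC)c(OCc2ccccc2)c1 | intermediate
14 | methyl 2-(benzyloxy)acetate | COC(=O)COCc1ccccc1 | starting material
15 | lithium enolate of methyl 2-(benzyloxy)acetate (not isolated) | COC(O[Li])=COCc1ccccc1 | intermediate
16 | methyl 2-(benzyloxy)-3-{3-(benzyloxy)-4-[4-(1,3-dioxolan-2-yl)-2-methoxyphenoxy]phenyl}-3-hydroxypropanoate, mixture of racemic diastereomers | COC(=O)C(OCc1ccccc1)C(O)c1ccc(Oc2ccc(C3OCCO3)cc2OC)c(OCc2ccccc2)c1 | intermediate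
17 | methyl 2-(benzyloxy)-3-{3-(benzyloxy)-4-[4-(1,3-dioxolan-2-yl)-2-methoxyphenoxy]phenyl}-3-oxopropanoate, racemic | COC(=O)C(OCc1ccccc1)C(=O)c1ccc(Oc2ccc(C3OCCO3)cc2OC)c(OCc2ccccc2)c1 | intermediate
18 | caesium enolate of 17, enolate oxygen cis to the ester (not isolated) | COC(=O)/C(OCc1ccccc1)=C(\[O-])c1ccc(Oc2ccc(C3OCCO3)cc2OC)c(OCc2ccccc2)c1.[Cs+] | intermediate
19 | 3,5-dimethoxybenzyne (not isolated) | COC1=CC(OC)=CC#C1 | intermediate
20 | aryl caesium O-aryl enol ether, aryloxy group cis to the ester (not isolated) | [Cs]c1c(OC)cc(OC)cc1O/C(c1ccc(Oc2ccc(C3OCCO3)cc2OC)c(OCc2ccccc2)c1)=C(/OCc1ccccc1)C(=O)OC | intermediate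
21 | 3-(benzyloxy)-2-{3-(benzyloxy)-4-[4-(1,3-dioxolan-2-yl)-2-methoxyphenoxy]phenyl}-5,7-dimethoxy-4H-chromen-4-one | COc1cc(OC)c2c(=O)c(OCc3ccccc3)c(-c3ccc(Oc4ccc(C5OCCO5)cc4OC)c(OCc4ccccc4)c3)oc2c1 | intermediate
22 | 4-{2-(benzyloxy)-4-[3-(benzyloxy)-5,7-dimethoxy-4-oxo-4H-chromen-2-yl]phenoxy}-3-methoxybenzaldehyde | COc1cc(OC)c2c(=O)c(OCc3ccccc3)c(-c3ccc(Oc4ccc(C=O)cc4OC)c(OCc4ccccc4)c3)oc2c1 | intermediate
23 | 2',4',6'-trihydroxyacetophenone | CC(=O)c1c(O)cc(O)cc1O | starting material
24 | 1-[2,4-bis(benzyloxy)-6-hydroxyphenyl]ethan-1-one | CC(=O)c1c(O)cc(OCc2ccccc2)cc1OCc1ccccc1 | intermediate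
25 | aldol adduct of 22 and 24, racemic beta-hydroxy ketone (not isolated) | O=C(CC(O)c1ccc(Oc2ccc(-c3oc4cc(OC)cc(OC)c4c(=O)c3OCc3ccccc3)cc2OCc2ccccc2)c(OC)c1)c1c(O)cc(OCc2ccccc2)cc1OCc1ccccc1 | intermediate
26 | (E)-1-[2,4-bis(benzyloxy)-6-hydroxyphenyl]-3-(4-{2-(benzyloxy)-4-[3-(benzyloxy)-5,7-dimethoxy-4-oxo-4H-chromen-2-yl]phenoxy}-3-methoxyphenyl)prop-2-en-1-one | O=C(/C=C/c1ccc(Oc2ccc(-c3oc4cc(OC)cc(OC)c4c(=O)c3OCc3ccccc3)cc2OCc2ccccc2)c(OC)c1)c1c(O)cc(OCc2ccccc2)cc1OCc1ccccc1 | intermediate
27 | trans-dihydroflavonol from 26, racemic, one enantiomer drawn (not isolated) | COc1cc(OC)c2c(=O)c(OCc3ccccc3)c(-c3ccc(Oc4ccc([C@@H]5[C@H](C(=O)c6c(OCc7ccccc7)cc(OCc7ccccc7)cc6O5)O)cc4OC)c(OCc4ccccc4)c3)oc2c1 | intermediate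
28 | 5,7-bis(benzyloxy)-2-(4-{2-(benzyloxy)-4-[3-(benzyloxy)-5,7-dimethoxy-4-oxo-4H-chromen-2-yl]phenoxy}-3-methoxyphenyl)-3-hydroxy-4H-chromen-4-one | COc1cc(OC)c2c(=O)c(OCc3ccccc3)c(-c3ccc(Oc4ccc(-c5oc6cc(OCc7ccccc7)cc(OCc7ccccc7)c6c(=O)c5O)cc4OC)c(OCc4ccccc4)c3)oc2c1 | intermediate
29 | 2-{4-[4-(3,5-dihydroxy-7-methoxy-4-oxo-4H-chromen-2-yl)-2-hydroxyphenoxy]-3-methoxyphenyl}-3,5,7-trihydroxy-4H-chromen-4-one | COc1cc(O)c2c(=O)c(O)c(-c3ccc(Oc4ccc(-c5oc6cc(O)cc(O)c6c(=O)c5O)cc4OC)c(O)c3)oc2c1 | target

**Step count and risks**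
Total: 14 steps. Longest linear sequence: 9 steps (from vanillin 9 through steps 4, 6, 7, 8, 9, 10, 12, 13 and 14).

Steps most likely to fail:

1. Step 9 (aryne annulation). The enolate may be arylated at carbon instead of oxygen, after which acyl transfer inserts the aryne into the C2–C3 bond of 17; alternatively the aryl anion may be protonated before it acylates, leaving an open enol ether. The fallback builds ring C of this unit by known chemistry, setting out from aldehyde 13. Claisen–Schmidt condensation of 13 with commercial 1-(2-hydroxy-4,6-dimethoxyphenyl)ethan-1-one (KOH, EtOH/THF, rt) should give the 2'-hydroxy-4',6'-dimethoxychalcone F1. Algar–Flynn–Oyamada oxidation (H2O2, NaOH, MeOH, 0 °C) should give the 3-hydroxy-5,7-dimethoxyflavone F2. O-Benzylation of its 3-hydroxyl (BnBr, K2CO3, DMF) returns to the route at 21.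

2. Step 13 (Algar–Flynn–Oyamada). With the 6'-benzyloxy group, ring closure through the alpha carbon and ring contraction towards an aurone may compete with flavonol formation, and retro-aldol cleavage of the chalcone is possible in the alkaline medium. The fallback separates ring closure from hydroxylation, setting out from chalcone 26. Oxidative cyclisation with I2 (catalytic) in DMSO at 120 °C should give the 5,7-bis(benzyloxy)flavone F3. Its only C3–H is lithiated (LiN(i-Pr)2, THF, −78 °C) and quenched with B(OMe)3 to the 3-(dimethoxyboryl)flavone F4. Oxidation of the C–B bond (H2O2, AcOH) returns to the route at 28.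

3. Step 14 (global deprotection). Demethylation may go beyond C5 (loss of the 7-methoxy or the guaiacyl methyl group) or stop short at C5, and benzyl cations may be transferred onto the electron-rich phloroglucinol ring. The fallback splits the deprotection into two orthogonal operations, setting out from 28. Hydrogenolysis (H2, Pd(OH)2/C, THF/MeOH, rt) should remove the four benzyl groups and give the 5-O-methyl ether of the target F5. Chelation-controlled demethylation at C5 (AlCl3, MeCN, 60 °C) returns to the route at 29.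

Further compounds
F1 | step 9 | (E)-3-{3-(benzyloxy)-4-[4-(1,3-dioxolan-2-yl)-2-methoxyphenoxy]phenyl}-1-(2-hydroxy-4,6-dimethoxyphenyl)prop-2-en-1-one | COc1cc(O)c(C(=O)/C=C/c2ccc(Oc3ccc(C4OCCO4)cc3OC)c(OCc3ccccc3)c2)c(OC)c1
F2 | step 9 | 2-{3-(benzyloxy)-4-[4-(1,3-dioxolan-2-yl)-2-methoxyphenoxy]phenyl}-3-hydroxy-5,7-dimethoxy-4H-chromen-4-one | COc1cc(OC)c2c(=O)c(O)c(-c3ccc(Oc4ccc(C5OCCO5)cc4OC)c(OCc4ccccc4)c3)oc2c1
F3 | step 13 | 5,7-bis(benzyloxy)-2-(4-{2-(benzyloxy)-4-[3-(benzyloxy)-5,7-dimethoxy-4-oxo-4H-chromen-2-yl]phenoxy}-3-methoxyphenyl)-4H-chromen-4-one | COc1cc(OC)c2c(=O)c(OCc3ccccc3)c(-c3ccc(Oc4ccc(-c5cc(=O)c6c(OCc7ccccc7)cc(OCc7ccccc7)cc6o5)cc4OC)c(OCc4ccccc4)c3)oc2c1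
F4 | step 13 | dimethyl 3-boronate of F3 (3-(dimethoxyboryl)flavone) | COc1cc(OC)c2c(=O)c(OCc3ccccc3)c(-c3ccc(Oc4ccc(-c5oc6cc(OCc7ccccc7)cc(OCc7ccccc7)c6c(=O)c5B(OC)OC)cc4OC)c(OCc4ccccc4)c3)oc2c1
F5 | step 14 | 2-{4-[4-(3-hydroxy-5,7-dimethoxy-4-oxo-4H-chromen-2-yl)-2-hydroxyphenoxy]-3-methoxyphenyl}-3,5,7-trihydroxy-4H-chromen-4-one | COc1cc(OC)c2c(=O)c(O)c(-c3ccc(Oc4ccc(-c5oc6cc(O)cc(O)c6c(=O)c5O)cc4OC)c(O)c3)oc2c1
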